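Ring A (C1–C5, C10; drimane numbering) shares its C5–C10 edge with ring B and carries the C4 gem-dimethyl group next to C5, which is α to the C6 oxygen. At the C6-ketone level, with a transient C1=C2 alkene, ring A is therefore the retron of an intramolecular Diels–Alder reaction. One thermal operation joins C3 to C4 and C10 to C5, closes rings A and B together, and creates C5 and C10 under the control of C9. Its precursor is acyclic: a Me2C=CH–C(=O) dienophile, the C7=C8 alkene (C6 and C9 cis, C12 as diethyl acetal) as tether, the C9 hydroxy tert-butyl ester, and an (E)-penta-2,4-dien-2-yl diene.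

Key step: step 6

Assumptions: ring A = C1–C5 + C10, ring B = C5–C10, C11 = carboxyl carbon on C9, C12 = formyl carbon on C8. The (S,S)-ProPhenol/Me2Zn system is taken to give (R)-4; the antipodal ligand would serve equally, because this C6 stereocentre only makes the C9 epimers of 14 separable and is erased in step 6. The target is taken to rest in the open acid/aldehyde form drawn.

Step 1
Reactants: 1 3,3-diethoxyprop-1-yne; 2 3-methylbut-2-enal
Product: 4 (4R)-1,1-diethoxy-6-methylhept-5-en-2-yn-4-ol, via methylzinc acetylide 3 (not isolated)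
Conditions: Me2Zn (3 equiv), (S,S)-ProPhenol (10 mol %), Ph3PO (20 mol %), toluene, 4 °C; aq NH4Cl
Reagents that add atoms: none
Why: Zinc–ProPhenol catalysed asymmetric alkynylation of an enal, in which the dinuclear zinc complex binds acetylide and aldehyde together and delivers the alkyne to one aldehyde face, so that C6 (a sacrificial stereocentre) should form in high enantiomeric purity.

Step 2
Reactants: 4 (4R)-1,1-diethoxy-6-methylhept-5-en-2-yn-4-ol
Product: 6 (2Z,4R)-1,1-diethoxy-2-iodo-6-methylhepta-2,5-dien-4-ol, via cyclic alkenylalanate 5 (not isolated)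
Conditions: NaAlH2(OCH2CH2OCH3)2 (1.3 equiv), THF, 0 to 23 °C; then I2, −78 to 0 °C; aq Na2S2O3
Reagents that add atoms: iodine, [I][I]
Why: Alkoxide-directed trans-hydroalumination of a propargylic alcohol followed by iodinolysis with retention puts hydrogen on C7 and iodine on C8 cis to C6, which fixes the cis C6/C9 geometry of the later tether; no stereocentre is formed and C6 is untouched.

Step 3
Reactants: 7 ethyltriphenylphosphonium bromide; 8 di-tert-butyl oxalate
Product: 10 tert-butyl 2-oxo-3-(triphenyl-λ5-phosphanylidene)butanoate, via ethylidenetriphenylphosphorane 9 (not isolated)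
Conditions: n-BuLi (1.0 equiv), THF, 0 °C; then 8, −78 to 23 °C
Reagents that add atoms: none
Why: Acylation of a non-stabilised phosphorus ylide by an oxalate ester, in which the expelled tert-butoxide deprotonates the acylphosphonium ion, so the unreactive stabilised keto ylide is the end point and no second acylation follows.

Step 4
Reactants: 10 tert-butyl 2-oxo-3-(triphenyl-λ5-phosphanylidene)butanoate; 11 acrolein
Product: 12 tert-butyl (3E)-3-methyl-2-oxohexa-3,5-dienoate
Conditions: toluene, BHT, 70 °C
Reagents that add atoms: none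
Why: Wittig olefination with a stabilised acyl ylide, which should place the keto ester trans to the vinyl group and so give the (E)-diene with the future C10 methyl cis to C2, as the cycloaddition requires.

Step 5
Reactants: 6 (2Z,4R)-1,1-diethoxy-2-iodo-6-methylhepta-2,5-dien-4-ol; 12 tert-butyl (3E)-3-methyl-2-oxohexa-3,5-dienoate
Product: 14 tert-butyl (2S,3E,5R)-3-(diethoxymethyl)-2,5-dihydroxy-7-methyl-2-[(2E)-penta-2,4-dien-2-yl]octa-3,6-dienoate, via dilithiated alkenyl alkoxide 13 (not isolated)
Conditions: t-BuLi (3.1 equiv), Et2O, −78 °C; then 12, −78 °C; aq NH4Cl; chromatography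
Reagents that add atoms: none
Why: Iodine–lithium exchange with retention of alkene geometry, then 1,2-addition of the alkenyllithium to the ketone carbonyl of the α-keto ester (the tert-butyl ester is shielded), creates C9 with little intrinsic bias; because C6 is a single enantiomer the two C9 epimers are diastereomers, and the (2S,5R)-isomer is isolated by chromatography.

Step 6
Reactants: 14 tert-butyl (2S,3E,5R)-3-(diethoxymethyl)-2,5-dihydroxy-7-methyl-2-[(2E)-penta-2,4-dien-2-yl]octa-3,6-dienoate
Product: 17 tert-butyl (5S,9S,10S)-12,12-diethoxy-9-hydroxy-6-oxodrima-1,7-dien-11-oate (trans-fused), via acyclic trienone 15 (not isolated), via cis-fused cycloadduct 16 (not isolated)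
Conditions: MnO2 (20 equiv), toluene, 23 °C; filter; BHT, 0.01 M, 105 °C; then DBU (0.3 equiv), 23 °C
Reagents that add atoms: none
Why: MnO2 oxidises only the bis-allylic C6 carbinol, and the cross-conjugated trienone 15 so released undergoes a concerted but asynchronous normal-electron-demand [4+2] cycloaddition in which the free diene terminus C3 bonds to the enone β-carbon C4 and the disubstituted terminus C10 to the α-carbon C5, the electronically matched orientation. The closest known reaction type is the type 1 intramolecular Diels–Alder reaction of 1,7,9-decatrien-3-ones set off by oxidation of the allylic alcohol. Ring A closes as the new cyclohexene of the cycloaddition and ring B as the fused six-membered ring spanned by the four-atom tether C6–C7=C8–C9, whose cis C6/C9 geometry holds both ends within bonding distance. C10 is controlled by C9: allylic 1,2-strain against the bulky C12 acetal, reinforced by an O–H···O hydrogen bond to it, keeps the small hydroxyl in the C7=C8 plane and turns the ester out of it, so that in the endo mode the dienophile meets the diene face that gives the 9α-OH/10β-CH3 relationship. C5 arises first as 5β-H (16) from the endo mode, preferred because the exo mode presses the tether against the inward-pointing C10 methyl, and DBU then equilibrates this enolisable centre to the more stable trans-decalin 17 (5α-H). The step needs site selectivity for C4=C5 over C7=C8, secured because C7=C8 lies only one atom from the diene, and endo over exo selectivity, which rests on the inward methyl and on secondary orbital overlap with the C6 carbonyl.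

Step 7
Reactants: 17 tert-butyl (5S,9S,10S)-12,12-diethoxy-9-hydroxy-6-oxodrima-1,7-dien-11-oate
Product: 18 tert-butyl (5S,9S,10S)-12,12-diethoxy-9-hydroxy-6-oxodrim-7-en-11-oate
Conditions: H2 (1–4 atm), RhCl(PPh3)3 (10 mol %), benzene/EtOH, 23 °C
Reagents that add atoms: none
Why: Homogeneous hydrogenation that discriminates by substitution: the cis-disubstituted C1=C2 alkene can bind rhodium, whereas the trisubstituted, electron-poor and doubly flanked C7=C8 cannot (as in the selective 1,2-saturation of steroidal 1,4-dien-3-ones); no stereocentre is formed.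

Step 8
Reactants: 18 tert-butyl (5S,9S,10S)-12,12-diethoxy-9-hydroxy-6-oxodrim-7-en-11-oate
Product: 19 tert-butyl (5S,6R,9S,10S)-12,12-diethoxy-6,9-dihydroxydrim-7-en-11-oate
Conditions: NaBH4, CeCl3·7H2O, EtOH/THF, −40 to 0 °C
Reagents that add atoms: none
Why: Luche 1,2-reduction, in which the β-face of C6 is screened by the axial C10 and C4β methyl groups, so hydride should arrive from the α-face and give the axial 6β-alcohol (6R); ethanol avoids acetal exchange.

Step 9
Reactants: 20 (2E,4E)-hexa-2,4-dienal; 21 malonic acid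
Product: 23 (2E,4E,6E)-octa-2,4,6-trienoic acid, via hexadienylidenemalonic acid 22 (not isolated)
Conditions: pyridine, piperidine (cat.), 90 °C
Reagents that add atoms: none
Why: Doebner modification of the Knoevenagel condensation, whose decarboxylation step should deliver the new C2=C3 alkene as the (E)-isomer and leave the two existing (E)-alkenes unchanged.

Step 10
Reactants: 19 tert-butyl (5S,6R,9S,10S)-12,12-diethoxy-6,9-dihydroxydrim-7-en-11-oate; 23 (2E,4E,6E)-octa-2,4,6-trienoic acid
Product: 25 tert-butyl (5S,6R,9S,10S)-12,12-diethoxy-9-hydroxy-6-[(2E,4E,6E)-octa-2,4,6-trienoyloxy]drim-7-en-11-oate, via mixed anhydride 24 (not isolated)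
Conditions: 2-methyl-6-nitrobenzoic anhydride (MNBA), DMAP, Et3N, toluene, 23 to 50 °C
Reagents that add atoms: none
Why: Shiina esterification (mixed anhydride, DMAP acyl transfer) should acylate the only secondary hydroxyl while the tertiary 9-OH stays inert, and C6 keeps its configuration because its C–O bond is not touched.

Step 11
Reactants: 25 tert-butyl (5S,6R,9S,10S)-12,12-diethoxy-9-hydroxy-6-[(2E,4E,6E)-octa-2,4,6-trienoyloxy]drim-7-en-11-oate
Product: 27 ustusoic acid B, via enal tert-butyl ester 26 (not isolated)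
Conditions: CF3CO2H/CH2Cl2/H2O (20:78:2), 0 to 23 °C
Reagents that add atoms: water, O
Why: Acidolysis, in which the allylic acetal hydrolyses first through its ethoxycarbenium ion and the tert-butyl ester then loses isobutene; the enal and carboxyl groups so formed disfavour ionisation at C6 and C9, so all four stereocentres and the trienoate should persist.

Compound list
1 | 3,3-diethoxyprop-1-yne | C#CC(OCC)OCC | starting material
2 | 3-methylbut-2-enal | CC(C)=CC=O | starting material
3 | (3,3-diethoxyprop-1-yn-1-yl)(methyl)zinc | C[Zn]C#CC(OCC)OCC | intermediate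
4 | (4R)-1,1-diethoxy-6-methylhept-5-en-2-yn-4-ol | CCOC(OCC)C#C[C@H](O)C=C(C)C | intermediate
5 | sodium cyclic alkenylalanate (1-oxa-2-aluminacyclopent-3-ene; Al on C8 and on O6) | [Na+].COCCO[Al-]1(OCCOC)O[C@H](C=C(C)C)C=C1C(OCC)OCC | intermediate
6 | (2Z,4R)-1,1-diethoxy-2-iodo-6-methylhepta-2,5-dien-4-ol | CCOC(OCC)/C(I)=C/[C@H](O)C=C(C)C | intermediate
7 | ethyltriphenylphosphonium bromide | CC[P+](c1ccccc1)(c1ccccc1)c1ccccc1.[Br-] | starting material
8 | di-tert-butyl oxalate | CC(C)(C)OC(=O)C(=O)OC(C)(C)C | starting material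
9 | ethylidenetriphenylphosphorane | CC=P(c1ccccc1)(c1ccccc1)c1ccccc1 | intermediate
10 | tert-butyl 2-oxo-3-(triphenyl-λ5-phosphanylidene)butanoate | CC(=P(c1ccccc1)(c1ccccc1)c1ccccc1)C(=O)C(=O)OC(C)(C)C | intermediate
11 | acrolein | C=CC=O | starting material
12 | tert-butyl (3E)-3-methyl-2-oxohexa-3,5-dienoate | C=C/C=C(\C)C(=O)C(=O)OC(C)(C)C | intermediate
13 | dilithiated alkenyl alkoxide from 6 (Li on C8 and on O6, geometry retained) | CCOC(OCC)/C([Li])=C/[C@H](O[Li])C=C(C)C | intermediate
14 | tert-butyl (2S,3E,5R)-3-(diethoxymethyl)-2,5-dihydroxy-7-methyl-2-[(2E)-penta-2,4-dien-2-yl]octa-3,6-dienoate (C6 and C9 cis on C7=C8) | CC(C)=C[C@@H](O)/C=C(/C(OCC)OCC)[C@](O)(C(=O)OC(C)(C)C)/C(C)=C/C=C | intermediate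
15 | tert-butyl (2S,3E)-3-(diethoxymethyl)-2-hydroxy-7-methyl-5-oxo-2-[(2E)-penta-2,4-dien-2-yl]octa-3,6-dienoate | CC(C)=CC(=O)/C=C(/C(OCC)OCC)[C@](O)(C(=O)OC(C)(C)C)/C(C)=C/C=C | intermediate
16 | tert-butyl (5R,9S,10S)-12,12-diethoxy-9-hydroxy-6-oxodrima-1,7-dien-11-oate (cis-fused: 5β-H, 10β-CH3, 9α-OH) | O=C1C=C(C(OCC)OCC)[C@](O)(C(=O)OC(C)(C)C)[C@@]2(C)C=CCC(C)(C)[C@@H]12 | intermediate
17 | tert-butyl (5S,9S,10S)-12,12-diethoxy-9-hydroxy-6-oxodrima-1,7-dien-11-oate (trans-fused: 5α-H, 10β-CH3, 9α-OH) | O=C1C=C(C(OCC)OCC)[C@](O)(C(=O)OC(C)(C)C)[C@@]2(C)C=CCC(C)(C)[C@H]12 | intermediate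
18 | tert-butyl (5S,9S,10S)-12,12-diethoxy-9-hydroxy-6-oxodrim-7-en-11-oate | O=C1C=C(C(OCC)OCC)[C@](O)(C(=O)OC(C)(C)C)[C@@]2(C)CCCC(C)(C)[C@H]12 | intermediate
19 | tert-butyl (5S,6R,9S,10S)-12,12-diethoxy-6,9-dihydroxydrim-7-en-11-oate (6β-OH, 9α-OH) | O[C@@H]1C=C(C(OCC)OCC)[C@](O)(C(=O)OC(C)(C)C)[C@@]2(C)CCCC(C)(C)[C@H]12 | intermediate
20 | (2E,4E)-hexa-2,4-dienal | C/C=C/C=C/C=O | starting material
21 | malonic acid | OC(=O)CC(=O)O | starting material
22 | 2-[(2E,4E)-hexa-2,4-dien-1-ylidene]malonic acid | C/C=C/C=C/C=C(C(=O)O)C(=O)O | intermediate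
23 | (2E,4E,6E)-octa-2,4,6-trienoic acid | C/C=C/C=C/C=C/C(=O)O | intermediate
24 | 2-methyl-6-nitrobenzoic (2E,4E,6E)-octa-2,4,6-trienoic anhydride | C/C=C/C=C/C=C/C(=O)OC(=O)c1c(C)cccc1[N+](=O)[O-] | intermediate
25 | tert-butyl (5S,6R,9S,10S)-12,12-diethoxy-9-hydroxy-6-[(2E,4E,6E)-octa-2,4,6-trienoyloxy]drim-7-en-11-oate | C/C=C/C=C/C=C/C(=O)O[C@@H]1C=C(C(OCC)OCC)[C@](O)(C(=O)OC(C)(C)C)[C@@]2(C)CCCC(C)(C)[C@H]12 | intermediate
26 | tert-butyl (5S,6R,9S,10S)-9-hydroxy-6-[(2E,4E,6E)-octa-2,4,6-trienoyloxy]-12-oxodrim-7-en-11-oate | C/C=C/C=C/C=C/C(=O)O[C@@H]1C=C(C=O)[C@](O)(C(=O)OC(C)(C)C)[C@@]2(C)CCCC(C)(C)[C@H]12 | intermediate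
27 | ustusoic acid B, (5S,6R,9S,10S)-9-hydroxy-6-[(2E,4E,6E)-octa-2,4,6-trienoyloxy]-12-oxodrim-7-en-11-oic acid | C/C=C/C=C/C=C/C(=O)O[C@@H]1C=C(C=O)[C@](O)(C(=O)O)[C@@]2(C)CCCC(C)(C)[C@H]12 | target

Total step count: 11. Longest linear sequence: 8 steps (1, 2, 5, 6, 7, 8, 10, 11).

Steps most likely to fail

Step 6. The cycloaddition may be too slow at a temperature the diene tolerates, because the C9 hydroxyl can close reversibly onto the C6 ketone and withdraw the activation of the dienophile. A [1,5]-hydrogen shift from the C10 methyl and leakage through the exo mode would then erode yield and facial selectivity. The fallback sets out from 14 and comes back at 17. N-(Trimethylsilyl)imidazole silylates both hydroxyls to give the bis(trimethylsilyl) ether F1. DDQ in CH2Cl2/pH 7 buffer oxidises only the bis-allylic C6 silyl ether to the O-silylated trienone F2, which can no longer close onto its ketone. Me2AlCl in CH2Cl2 (−78 to −30 °C) then promotes the same cycloaddition by complexing the carbonyl, where the endo preference should be larger, to give the silylated cis-fused cycloadduct F3. Bu4NF removes the silyl group and, being basic, equilibrates C5 to deliver 17.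

Step 5. Facial discrimination at the ketone may be poor, so that much material is lost as the unwanted C9 epimer. Separation of the epimers may be hard, and proton transfer from the C10 methyl of 12 or attack of the C6 alkoxide on the ester may compete. The fallback sets out from 6 and comes back at 14, and it sets C9 by catalyst control. Et3SiCl/imidazole gives the triethylsilyl ether F4. t-BuLi followed by 8 gives the alkenyl keto ester F5. Rhodium-catalysed hydrogenative coupling of a 1,3-enyne with an α-keto ester follows (H2 1 atm, [Rh(cod)2]OTf, a WALPHOS-type chiral bisphosphine, Ph3CCO2H, pent-1-en-3-yne, ClCH2CH2Cl). It joins the methyl-bearing alkyne carbon to the ketone with syn delivery of hydrogen, so the same (E)-diene arises, giving the silylated tertiary alcohol F6. HF·pyridine then frees 14.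

Step 10. Acyl transfer to the axial 6β-hydroxyl, flanked by two syn-axial methyl groups, may be sluggish, and long exposure of the activated trienoyl unit to DMAP may cause alkene isomerisation or deconjugation. The fallback sets out from 19 and comes back at 25. The small diethylphosphonoacetic acid is attached first (DCC, DMAP, CH2Cl2) to give the phosphonoacetate F7. A Horner–Wadsworth–Emmons reaction under Masamune–Roush conditions (LiCl, DBU, MeCN) with 20 then builds the (E,E,E)-trienoate on the hindered oxygen and gives 25.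

Further compounds
F1 | step 6 | tert-butyl (2S,3E,5R)-3-(diethoxymethyl)-7-methyl-2-[(2E)-penta-2,4-dien-2-yl]-2,5-bis(trimethylsilyloxy)octa-3,6-dienoate | CC(C)=C[C@@H](O[Si](C)(C)C)/C=C(/C(OCC)OCC)[C@](O[Si](C)(C)C)(C(=O)OC(C)(C)C)/C(C)=C/C=C
F2 | step 6 | tert-butyl (2S,3E)-3-(diethoxymethyl)-7-methyl-5-oxo-2-[(2E)-penta-2,4-dien-2-yl]-2-(trimethylsilyloxy)octa-3,6-dienoate | CC(C)=CC(=O)/C=C(/C(OCC)OCC)[C@](O[Si](C)(C)C)(C(=O)OC(C)(C)C)/C(C)=C/C=C
F3 | step 6 | tert-butyl (5R,9S,10S)-12,12-diethoxy-6-oxo-9-(trimethylsilyloxy)drima-1,7-dien-11-oate (cis-fused) | O=C1C=C(C(OCC)OCC)[C@](O[Si](C)(C)C)(C(=O)OC(C)(C)C)[C@@]2(C)C=CCC(C)(C)[C@@H]12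
F4 | step 5 | (2Z,4R)-1,1-diethoxy-2-iodo-6-methyl-4-(triethylsilyloxy)hepta-2,5-diene | CCOC(OCC)/C(I)=C/[C@H](O[Si](CC)(CC)CC)C=C(C)C
F5 | step 5 | tert-butyl (3Z,5R)-3-(diethoxymethyl)-7-methyl-2-oxo-5-(triethylsilyloxy)octa-3,6-dienoate | CC(C)=C[C@@H](O[Si](CC)(CC)CC)/C=C(/C(OCC)OCC)C(=O)C(=O)OC(C)(C)C
F6 | step 5 | tert-butyl (2S,3E,5R)-3-(diethoxymethyl)-2-hydroxy-7-methyl-2-[(2E)-penta-2,4-dien-2-yl]-5-(triethylsilyloxy)octa-3,6-dienoate | CC(C)=C[C@@H](O[Si](CC)(CC)CC)/C=C(/C(OCC)OCC)[C@](O)(C(=O)OC(C)(C)C)/C(C)=C/C=C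
F7 | step 10 | tert-butyl (5S,6R,9S,10S)-6-[2-(diethoxyphosphoryl)acetoxy]-12,12-diethoxy-9-hydroxydrim-7-en-11-oate | CCOP(=O)(OCC)CC(=O)O[C@@H]1C=C(C(OCC)OCC)[C@](O)(C(=O)OC(C)(C)C)[C@@]2(C)CCCC(C)(C)[C@H]12
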